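**Strategy.** The target (benzofuran numbering O1, C2, C3, C3a, C4–C7, C7a) hides a β-keto ester. O1–C7a=C3a–C4(OMe), spanning the dihydrofuran and cyclohexadiene rings, is a vinylogous carbonate, so C4 with its methoxy group is carried as a methyl ester and C7a as the ketone. The key step turns an open-chain α-substituted β-keto ester into the dihydrofuran: catalyst-controlled epoxidation of the C2=CMe2 alkene, then 5-exo opening by the only available enol oxygen, forms O1–C2, sets C2 trans to C3 and frees the tertiary alcohol. The cis C6–OH/C7-acyl aldol is stored as an isoxazoline made from a chiral butenolide. Ester methylenation and ring-closing metathesis then build the carbocycle (C4=C5).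

Key step: step 9

Assumption 1: the (S)-configured PHOX ligand is assumed to deliver the C3 configuration drawn in step 8; if the sense of induction is the opposite, its enantiomer is used.
Assumption 2: the benzoate is carried as an aryl bromide until step 12, because a methyl benzoate would be methylenated in step 10 before the less electrophilic dihydrofuran ester.
Locants C2–C7a in the text are those of the target's benzofuran core.

Step 1
Reactants: 1 3-phenylpropanal
Product: 2 3-phenylpropanal oxime (E/Z mixture)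
Conditions: NH2OH·HCl, NaOAc, EtOH/H2O, 23 °C
Reagents that add atoms: hydroxylamine hydrochloride (NO.Cl)
Why: Condensation of the aldehyde with hydroxylamine (oxime formation) gives the nitrile oxide precursor.

Step 2
Reactants: 2 3-phenylpropanal oxime; 3 (S)-5-(hydroxymethyl)furan-2(5H)-one
Product: 5 (3aR,6R,6aS)-6-(hydroxymethyl)-3-(2-phenylethyl)-6,6a-dihydrofuro[3,4-d][1,2]oxazol-4(3aH)-one, via 3-phenylpropanenitrile oxide 4 (not isolated)
Conditions: PhI(OAc)2 (added over 2 h), CF3CO2H (cat.), MeOH, 0 °C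
Reagents that add atoms: none
Why: Amine-free oxidation of the oxime (no racemisation of the butenolide) gives the nitrile oxide, whose 1,3-dipolar cycloaddition should occur anti to the hydroxymethyl group with oxygen bonding to the β-carbon, so that the future C6–O and C7–C(acyl) bonds are set cis and in the required absolute sense in one event.

Step 3
Reactants: 5 the hydroxymethyl cycloadduct
Product: 6 (3aR,6S,6aS)-6-(iodomethyl)-3-(2-phenylethyl)-6,6a-dihydrofuro[3,4-d][1,2]oxazol-4(3aH)-one
Conditions: I2, PPh3, imidazole, CH2Cl2, 0 → 23 °C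
Reagents that add atoms: iodine (II)
Why: Appel iodination of the unhindered primary alcohol; no stereocentre is touched.

Step 4
Reactants: 6 the iodomethyl lactone
Product: 7 (4R,5R)-3-(2-phenylethyl)-5-vinyl-4,5-dihydro-1,2-oxazole-4-carboxylic acid
Conditions: Zn dust, AcOH, THF, 0 → 23 °C
Reagents that add atoms: none
Why: Zinc-mediated reductive β-elimination (the reverse of an iodolactonisation) should be much faster than N–O reduction and unveils the vinyl group (future C5) and the carboxylic acid (future C7a) under acidic conditions in which the cis C6/C7 pair cannot epimerise.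

Step 5
Reactants: 7 the cis-isoxazoline acid
Product: 9 methyl 3-oxo-3-[(4R,5R)-3-(2-phenylethyl)-5-vinyl-4,5-dihydro-1,2-oxazol-4-yl]propanoate, via acyl imidazolide 8 (not isolated)
Conditions: CDI, THF, 23 °C; then Mg(O2CCH2CO2Me)2, THF, 23 °C; aq HCl work-up
Reagents that add atoms: magnesium bis(methyl malonate) (COC(=O)CC(=O)[O-].COC(=O)CC(=O)[O-].[Mg+2])
Why: Masamune–Brooks decarboxylative Claisen condensation under near-neutral conditions makes the β-keto ester (C7a ketone, C3a methylene, C4 ester) with little risk to the C7 centre, because the product rests as its magnesium chelate enolised towards C3a.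

Step 6
Reactants: 10 5-bromo-2-hydroxybenzaldehyde
Product: 11 5-bromo-2-[(tert-butyldimethylsilyl)oxy]benzaldehyde
Conditions: TBSCl, imidazole, DMF, 23 °C
Reagents that add atoms: tert-butyldimethylsilyl chloride (CC(C)(C)[Si](C)(C)Cl)
Why: Silylation masks the phenol so that it can neither compete as an oxygen nucleophile in step 9 nor add to the ketone.

Step 7
Reactants: 11 the silylated aldehyde
Product: 13 racemic 1-{5-bromo-2-[(tert-butyldimethylsilyl)oxy]phenyl}-3-methylbut-2-en-1-yl methyl carbonate, via magnesium alkoxide 12 (not isolated)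
Conditions: Me2C=CHMgBr, THF, −78 °C; then ClCO2Me, −78 → 0 °C
Reagents that add atoms: (2-methylprop-1-en-1-yl)magnesium bromide (CC(C)=C[Mg]Br); methyl chloroformate (COC(=O)Cl)
Why: Grignard 1,2-addition to the aldehyde followed by acylation of the alkoxide in the same flask gives the allylic carbonate; its configuration is irrelevant because step 8 goes through a common allyl complex.

Step 8
Reactants: 9 the β-keto ester; 13 the allylic carbonate
Product: 14 methyl (3S)-3-{5-bromo-2-[(tert-butyldimethylsilyl)oxy]phenyl}-5-methyl-2-{[(4R,5R)-3-(2-phenylethyl)-5-vinyl-4,5-dihydro-1,2-oxazol-4-yl]carbonyl}hex-4-enoate (mixture of epimers at the α-carbon)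
Conditions: Pd2(dba)3·CHCl3 (2.5 mol %), (S)-t-Bu-PHOX (6 mol %), THF, 23 °C
Reagents that add atoms: none
Why: Tsuji–Trost asymmetric allylic alkylation: the 1-aryl-3,3-dimethylallyl palladium complex exchanges its enantiofaces through the CMe2 terminus, and the β-keto ester enolate attacks the less hindered aryl-bearing terminus under ligand control, which forms C3–C3a and sets C3; the epimeric α-centre becomes sp2 in step 9.

Step 9
Reactants: 14 the C-allylated β-keto ester
Product: 16 methyl (4R,5R)-4-{5-bromo-2-[(tert-butyldimethylsilyl)oxy]phenyl}-5-(2-hydroxypropan-2-yl)-2-[(4R,5R)-3-(2-phenylethyl)-5-vinyl-4,5-dihydro-1,2-oxazol-4-yl]-4,5-dihydrofuran-3-carboxylate, via epoxide 15 (not isolated)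
Conditions: ent-Shi ketone (L-fructose-derived, 30 mol %), KHSO5 (as Oxone), K2CO3, Bu4NHSO4, MeCN/(MeO)2CH2/aq Na2B4O7 buffer (pH about 10.5), 0 °C
Reagents that add atoms: potassium peroxymonosulfate (OOS(=O)(=O)[O-].[K+])
Why: The dioxirane of the ent-Shi ketone should epoxidise the trisubstituted C2=CMe2 alkene through the usual spiro transition state to the (2S)-epoxide 15, and the enol oxygen of the C7a ketone then opens it at C2 by SN2 attack with inversion, which forms O1–C2, the dihydrofuran ring and the tertiary alcohol in one operation. The closest known reaction type is the Shi epoxidation combined with the epoxide-opening cyclisation of 2-prenyl 1,3-dicarbonyl compounds to 2-(2-hydroxypropan-2-yl)-2,3-dihydrofurans. The dihydrofuran ring closes in the 5-exo-tet mode. C2 is controlled by the catalyst (face of oxygen transfer) and by the stereospecific inversion, which places the hydroxyisopropyl group trans to the aryl group at C3 set in step 8. The step needs chemoselectivity for the electron-rich trisubstituted alkene over the vinyl group, which dioxiranes show, and closure through the correct oxygen, which the substrate secures because the C4 oxygen is locked in the methyl ester, the phenol is silylated and enolisation towards C3a is strongly preferred. It also needs 5-exo rather than 6-endo opening, which the basic medium secures by directing attack to the less substituted epoxide carbon.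

Step 10
Reactants: 16 the dihydrofuran ester
Product: 17 2-[(2R,3R)-3-{5-bromo-2-[(tert-butyldimethylsilyl)oxy]phenyl}-4-(1-methoxyethenyl)-5-[(4R,5R)-3-(2-phenylethyl)-5-vinyl-4,5-dihydro-1,2-oxazol-4-yl]-2,3-dihydrofuran-2-yl]propan-2-ol
Conditions: Cp2Ti(μ-Cl)(μ-CH2)AlMe2 (3 equiv), pyridine, THF/toluene, −40 → 23 °C; aq NaOH quench
Reagents that add atoms: Tebbe reagent (C[Al-]1(C)C[Ti](C2C=CC=C2)(C2C=CC=C2)[Cl+]1)
Why: Tebbe methylenation converts the only ester present into the methyl enol ether, so that the ester methoxy group becomes the C4–OMe group of the target; one equivalent is consumed by the tertiary alcohol.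

Step 11
Reactants: 17 the methoxyvinyl diene
Product: 18 the (2R,3R,6R,7R) tricyclic aryl bromide (the target skeleton with 5-bromo-2-silyloxyphenyl at C3 and a cis-fused 2-isoxazoline bridging O6 and C7)
Conditions: second-generation Grubbs catalyst RuCl2(=CHPh)(PCy3)(H2IMes) (10 mol %), toluene, 70 °C
Reagents that add atoms: none
Why: Ring-closing metathesis starts at the vinyl group and closes onto the 1,1-disubstituted enol ether, which forms C4=C5 and the six-membered ring; only the cis-disposed isoxazoline substituents can reach each other, so the ring fusion is cis.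

Step 12
Reactants: 18 the tricyclic aryl bromide
Product: 20 the (2R,3R,6R,7R) tricyclic phenol methyl ester (as 18 with 2-hydroxy-5-(methoxycarbonyl)phenyl at C3), via silyl ether ester 19 (not isolated)
Conditions: Pd(OAc)2 (5 mol %), Xantphos (10 mol %), CO (1 atm), Et3N, MeOH/toluene, 70 °C; then K2CO3 (cat.), MeOH, 23 °C
Reagents that add atoms: carbon monoxide ([C-]#[O+]); methanol (CO)
Why: Palladium-catalysed methoxycarbonylation of the aryl bromide installs the benzoate, and base-catalysed methanolysis then removes the silyl group from the now electron-poor phenol; the dienol ether is stable to base.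

Step 13
Reactants: 20 the tricyclic phenol methyl ester
Product: 22 methyl 4-hydroxy-3-[(2R,3R,6R,7R)-6-hydroxy-2-(2-hydroxypropan-2-yl)-4-methoxy-7-(3-phenylpropanoyl)-2,3,6,7-tetrahydro-1-benzofuran-3-yl]benzoate, via hydroxy imine 21 (not isolated)
Conditions: SmI2, THF, 0 °C; then B(OH)3, H2O, 23 °C
Reagents that add atoms: water (O)
Why: Reductive N–O cleavage of the isoxazoline by SmI2 and hydrolysis of the resulting ketimine by aqueous boric acid should unveil the cis C6–OH/C7-acyl pair with retention at both centres under near-neutral conditions, which avoid epimerisation, retro-aldol cleavage and dehydration to the arene.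

**Compound list**

1 | 3-phenylpropanal | O=CCCc1ccccc1 | starting material
2 | 3-phenylpropanal oxime | ON=CCCc1ccccc1 | intermediate
3 | (S)-5-(hydroxymethyl)furan-2(5H)-one | O=C1O[C@H](CO)C=C1 | starting material
4 | 3-phenylpropanenitrile oxide | [O-][N+]#CCCc1ccccc1 | intermediate
5 | (3aR,6R,6aS)-6-(hydroxymethyl)-3-(2-phenylethyl)-6,6a-dihydrofuro[3,4-d][1,2]oxazol-4(3aH)-one (isoxazoline anti to CH2OH) | O=C1O[C@H](CO)[C@H]2ON=C(CCc3ccccc3)[C@@H]12 | intermediate
6 | (3aR,6S,6aS)-6-(iodomethyl)-3-(2-phenylethyl)-6,6a-dihydrofuro[3,4-d][1,2]oxazol-4(3aH)-one | O=C1O[C@H](CI)[C@H]2ON=C(CCc3ccccc3)[C@@H]12 | intermediate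
7 | (4R,5R)-3-(2-phenylethyl)-5-vinyl-4,5-dihydro-1,2-oxazole-4-carboxylic acid (cis) | OC(=O)[C@@H]1C(CCc2ccccc2)=NO[C@@H]1C=C | intermediate
8 | 1H-imidazol-1-yl [(4R,5R)-3-(2-phenylethyl)-5-vinyl-4,5-dihydro-1,2-oxazol-4-yl] ketone (acyl imidazolide) | O=C(n1ccnc1)[C@@H]1C(CCc2ccccc2)=NO[C@@H]1C=C | intermediate
9 | methyl 3-oxo-3-[(4R,5R)-3-(2-phenylethyl)-5-vinyl-4,5-dihydro-1,2-oxazol-4-yl]propanoate | COC(=O)CC(=O)[C@@H]1C(CCc2ccccc2)=NO[C@@H]1C=C | intermediate
10 | 5-bromo-2-hydroxybenzaldehyde | O=Cc1cc(Br)ccc1O | starting material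
11 | 5-bromo-2-[(tert-butyldimethylsilyl)oxy]benzaldehyde | O=Cc1cc(Br)ccc1O[Si](C)(C)C(C)(C)C | intermediate
12 | bromomagnesium 1-{5-bromo-2-[(tert-butyldimethylsilyl)oxy]phenyl}-3-methylbut-2-en-1-olate (racemic) | CC(C)=CC(O[Mg]Br)c1cc(Br)ccc1O[Si](C)(C)C(C)(C)C | intermediate
13 | racemic 1-{5-bromo-2-[(tert-butyldimethylsilyl)oxy]phenyl}-3-methylbut-2-en-1-yl methyl carbonate | COC(=O)OC(C=C(C)C)c1cc(Br)ccc1O[Si](C)(C)C(C)(C)C | intermediate
14 | methyl (3S)-3-{5-bromo-2-[(tert-butyldimethylsilyl)oxy]phenyl}-5-methyl-2-{[(4R,5R)-3-(2-phenylethyl)-5-vinyl-4,5-dihydro-1,2-oxazol-4-yl]carbonyl}hex-4-enoate (epimers at C2 of the chain) | COC(=O)C(C(=O)[C@@H]1C(CCc2ccccc2)=NO[C@@H]1C=C)[C@H](C=C(C)C)c1cc(Br)ccc1O[Si](C)(C)C(C)(C)C | intermediate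
15 | methyl (3S)-3-{5-bromo-2-[(tert-butyldimethylsilyl)oxy]phenyl}-3-[(2S)-3,3-dimethyloxiran-2-yl]-2-{[(4R,5R)-3-(2-phenylethyl)-5-vinyl-4,5-dihydro-1,2-oxazol-4-yl]carbonyl}propanoate | COC(=O)C(C(=O)[C@@H]1C(CCc2ccccc2)=NO[C@@H]1C=C)[C@H]([C@@H]1OC1(C)C)c1cc(Br)ccc1O[Si](C)(C)C(C)(C)C | intermediate
16 | methyl (4R,5R)-4-{5-bromo-2-[(tert-butyldimethylsilyl)oxy]phenyl}-5-(2-hydroxypropan-2-yl)-2-[(4R,5R)-3-(2-phenylethyl)-5-vinyl-4,5-dihydro-1,2-oxazol-4-yl]-4,5-dihydrofuran-3-carboxylate (aryl and hydroxyisopropyl trans) | COC(=O)C1=C([C@@H]2C(CCc3ccccc3)=NO[C@@H]2C=C)O[C@@H](C(C)(C)O)[C@@H]1c1cc(Br)ccc1O[Si](C)(C)C(C)(C)C | intermediate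
17 | 2-[(2R,3R)-3-{5-bromo-2-[(tert-butyldimethylsilyl)oxy]phenyl}-4-(1-methoxyethenyl)-5-[(4R,5R)-3-(2-phenylethyl)-5-vinyl-4,5-dihydro-1,2-oxazol-4-yl]-2,3-dihydrofuran-2-yl]propan-2-ol | C=C(OC)C1=C([C@@H]2C(CCc3ccccc3)=NO[C@@H]2C=C)O[C@@H](C(C)(C)O)[C@@H]1c1cc(Br)ccc1O[Si](C)(C)C(C)(C)C | intermediate
18 | (2R,3R,6R,7R; target numbering) 2-[3-{5-bromo-2-[(tert-butyldimethylsilyl)oxy]phenyl}-4-methoxy-2,3,6,7-tetrahydro-1-benzofuran-2-yl]propan-2-ol in which O6 and C7 are bridged by N=C(CH2CH2Ph) as a cis-fused 2-isoxazoline | COC1=C[C@H]2ON=C(CCc3ccccc3)[C@H]2C2=C1[C@@H](c1cc(Br)ccc1O[Si](C)(C)C(C)(C)C)[C@H](C(C)(C)O)O2 | intermediate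
19 | as 18, with 2-[(tert-butyldimethylsilyl)oxy]-5-(methoxycarbonyl)phenyl at C3 | COC1=C[C@H]2ON=C(CCc3ccccc3)[C@H]2C2=C1[C@@H](c1cc(C(=O)OC)ccc1O[Si](C)(C)C(C)(C)C)[C@H](C(C)(C)O)O2 | intermediate
20 | as 18, with 2-hydroxy-5-(methoxycarbonyl)phenyl at C3 (the isoxazoline-masked target) | COC1=C[C@H]2ON=C(CCc3ccccc3)[C@H]2C2=C1[C@@H](c1cc(C(=O)OC)ccc1O)[C@H](C(C)(C)O)O2 | intermediate
21 | methyl 4-hydroxy-3-[(2R,3R,6R,7R)-6-hydroxy-2-(2-hydroxypropan-2-yl)-7-(1-imino-3-phenylpropyl)-4-methoxy-2,3,6,7-tetrahydro-1-benzofuran-3-yl]benzoate | COC1=C[C@@H](O)[C@@H](C(=N)CCc3ccccc3)C2=C1[C@@H](c1cc(C(=O)OC)ccc1O)[C@H](C(C)(C)O)O2 | intermediate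
22 | methyl 4-hydroxy-3-[(2R,3R,6R,7R)-6-hydroxy-2-(2-hydroxypropan-2-yl)-4-methoxy-7-(3-phenylpropanoyl)-2,3,6,7-tetrahydro-1-benzofuran-3-yl]benzoate | COC(=O)c1ccc(O)c([C@@H]2C3=C(O[C@H]2C(C)(C)O)[C@H](C(=O)CCc2ccccc2)[C@H](O)C=C3OC)c1 | target

**Total step count:** 13. **Longest linear sequence:** 11 steps (steps 1–5 and 8–13).

**Steps most likely to fail**

Step 9 (key step). Oxygen transfer may occur with poor facial selectivity next to the crowded C3 centre, the β-keto ester may be hydroxylated through its enolate, or C7 may epimerise in the basic buffer. The fallback sets out from 14 and closes the same O1–C2 bond under substrate control by 5-exo iodoetherification (NIS, CH2Cl2, −20 °C). A(1,3) strain between the cis-methyl group and the C3 substituents holds C3–H in the alkene plane, so the enol oxygen should add anti to the aryl group. This should give the 2,3-trans tertiary iodide methyl (4R,5R)-4-{5-bromo-2-[(tert-butyldimethylsilyl)oxy]phenyl}-5-(2-iodopropan-2-yl)-2-[(4R,5R)-3-(2-phenylethyl)-5-vinyl-4,5-dihydro-1,2-oxazol-4-yl]-4,5-dihydrofuran-3-carboxylate F1. Silver-assisted hydrolysis of F1 (AgOTf, 2,6-lutidine, acetone/H2O) then gives 16, where the route is rejoined.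

Step 8. The ionisation and attack sequence on the hindered ortho-silyloxy aryl allyl unit may give poor regio- or enantiocontrol, and zerovalent palladium may also ionise the allylic C–O bond of the vinyl isoxazoline. The fallback sets C3 on a separate fragment and joins the fragments by acylation. {5-Bromo-2-[(tert-butyldimethylsilyl)oxy]phenyl}boronic acid F3 (from commercial (5-bromo-2-hydroxyphenyl)boronic acid and TBSCl) is added to methyl (2E)-5-methylhexa-2,4-dienoate (taken as commercial) by rhodium-catalysed asymmetric 1,4-addition ([Rh(OH)(cod)]2, (R)-BINAP, dioxane/H2O). This should give methyl (3R)-3-{5-bromo-2-[(tert-butyldimethylsilyl)oxy]phenyl}-5-methylhex-4-enoate F2. The lithium enolate of F2 (LDA, THF, −78 °C) is then acylated by imidazolide 8, made from 7 as in step 5, in a crossed Claisen condensation. The fallback therefore sets out from 7 and comes back at 14.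

Step 12. Zerovalent palladium may ionise the allylic C6–O bond of the isoxazoline at 70 °C, which would open the ring and let the six-membered ring aromatise. The fallback sets out from 18 and avoids palladium. Deprotonation of the tertiary alcohol (MeLi), bromine–lithium exchange (t-BuLi, THF, −100 °C) and carboxylation with CO2 should give 4-[(tert-butyldimethylsilyl)oxy]-3-[(2R,3R,6R,7R)-tricyclic isoxazoline core of 18]benzoic acid F4. Esterification of F4 with TMSCHN2 (MeOH/toluene, 0 °C) gives 19, and methanolysis (K2CO3 cat., MeOH) gives 20, where the route is rejoined.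

**Further compounds**

F1 | step 9 | methyl (4R,5R)-4-{5-bromo-2-[(tert-butyldimethylsilyl)oxy]phenyl}-5-(2-iodopropan-2-yl)-2-[(4R,5R)-3-(2-phenylethyl)-5-vinyl-4,5-dihydro-1,2-oxazol-4-yl]-4,5-dihydrofuran-3-carboxylate | COC(=O)C1=C([C@@H]2C(CCc3ccccc3)=NO[C@@H]2C=C)O[C@@H](C(C)(C)I)[C@@H]1c1cc(Br)ccc1O[Si](C)(C)C(C)(C)C
F2 | step 8 | methyl (3R)-3-{5-bromo-2-[(tert-butyldimethylsilyl)oxy]phenyl}-5-methylhex-4-enoate | COC(=O)C[C@H](C=C(C)C)c1cc(Br)ccc1O[Si](C)(C)C(C)(C)C
F3 | step 8 | {5-bromo-2-[(tert-butyldimethylsilyl)oxy]phenyl}boronic acid | OB(O)c1cc(Br)ccc1O[Si](C)(C)C(C)(C)C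
F4 | step 12 | 4-[(tert-butyldimethylsilyl)oxy]-3-[(2R,3R,6R,7R)-tricyclic isoxazoline core of 18]benzoic acid | COC1=C[C@H]2ON=C(CCc3ccccc3)[C@H]2C2=C1[C@@H](c1cc(C(=O)O)ccc1O[Si](C)(C)C(C)(C)C)[C@H](C(C)(C)O)O2
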